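I wanted to know how much target this flask held at 5.0 h, and whether any step taken then could add to it.

common to all: initiator 5 mol%

|  | starting material | partner | temperature | remark | time |
|---|---|---|---|---|---|
| west | 0.066 M | 4 equiv | 80 °C | the very flask that is asked about, followed so far |  |
| east | 0.033 M | 4 equiv | 65 °C | run made earlier |  |
| flask | 0.066 M | 4.00 equiv | 80 °C |  | 5.0 h |

west run (percent of the starting material charged)

| time / h | target / % | starting material / % |
|---|---|---|
| 0.167 | 19 | 47 |
| 0.500 | 33 | 15 |
| 0.833 | 36 | 9 |
| 1.33 | 40 | 5 |
| 2.00 | 41 | 5 |
| 2.50 | 45 | 0 |
| 3.00 | 44 | 2 |

east run (percent of the starting material charged)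

| time / min | target / % | starting material / % |
|---|---|---|
| 5.00 | 1 | 90 |
| 12.0 | 6 | 84 |
| 25.0 | 10 | 70 |
| 40.0 | 10 | 59 |
| 50.0 | 17 | 53 |
| 60.0 | 20 | 45 |
| 80.0 | 23 | 39 |

(standard deviation of a reading: 2 percentage points)

* target, in percent of the starting material first charged, at 5.0 h
* the remedy with the largest gain of target, or "none" below 2 percentage points (elm / ash / maple / larch / none)
* target present, in percent of the starting material first charged, after elm
* target present, in percent of the starting material first charged, after maple

- elm: at 5.0 h take out 90% of the released group then present, then wait 5.0 h
- ash: change nothing and wait 5.0 h more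
- maple: at 5.0 h raise the temperature by 25 K, then wait 5.0 h
- larch: at 5.0 h add partner, 100% of the amount charged, then wait 5.0 h

- additions bring no volume worth counting

I went down the time scales of the west run, which is this flask followed so far, starting with the fastest. Starting material, the limiting reagent against 4.00 equiv of partner, moved first: half had gone by 0.167 h, and its reading was 0% at 2.50 h. The target rose more slowly and flattened at about that time, for its last two readings, 45% and 44%, differ by 1 percentage point, less than the scatter. Any decay of target was the slowest rung, too slow to read, and since the time asked is twice that of the flattening, I pictured the flask at 5.0 h as it stood at the last readings.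

I then followed one molecule of starting material, which either became target or was lost elsewhere, and took that fork once. The odds at the fork, target made against starting material lost to other ends (a selectivity factor), read 0.818 at 2.50 h, which is a share of 45.0% for target, and that was my figure for 5.0 h. The last two readings of starting material, 0% and 2%, lie within the scatter of 2 points around zero, so I counted on no further material for a remedy to turn into target and chose none.

The forecast gave 45% now, 45% after elm, 45% after maple and none as best: “With nothing left to convert, extra partner, removing released group, heating or waiting should each change little.” The flask gave 45.1%, 45.1% after elm, 45.1% after maple and none as best.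

    2 starting material → self-condensation product (k = 0.620 M⁻¹ min⁻¹, Ea = 86.0 kJ mol⁻¹)
    partner + first chain carrier ⇌ target + second chain carrier (K = 0.0580, k = 33000 M⁻¹ min⁻¹, Ea = 41.0 kJ mol⁻¹, ΔH = −76.0 kJ mol⁻¹)
    initiator → 2 initiating radical (k = 0.0140 min⁻¹, Ea = 111 kJ mol⁻¹)
    starting material + second chain carrier → released group + first chain carrier (k = 1.20 × 10⁵ M⁻¹ min⁻¹, Ea = 37.0 kJ mol⁻¹)
    starting material + initiating radical → capped initiator + first chain carrier (k = 16000 M⁻¹ s⁻¹, Ea = 10.0 kJ mol⁻¹)
    2 second chain carrier → ended chains (k = 1.80 × 10⁷ M⁻¹ s⁻¹, Ea = 14.0 kJ mol⁻¹)
    (constants at 80 °C)

The other end of the fork was self-condensation: without that step the flask reached 97.5% instead of 45.1%. At 5.0 h the odds stood as target against self-condensation product, 0.823. Second chain carrier ends in pairs, so I took its level, and with it the odds, to go with the root of the initiator charge. For the neighbour with 20 mol% of initiator that gave odds of 1.64 and a share of 62.1%; that flask gave 62.8%.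

The data are simulated from invented constants, and the scatter is random.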